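The earlier runs and the new flask are calculated with constants of no real substance.

Early readings in these runs are thin, so settle first which number must be good.

all flasks: substrate 0.10 M

| charge | reagent | remark | time |
|---|---|---|---|
| zeta | 0.061 M | run made earlier |  |
| alpha | 0.23 M | run made earlier |  |
| midnight | 0.120 M |  | 40 h |
| autumn | 0.300 M |  | 40 h |

| run | time / h | target / % | side product / % | intermediate / % | substrate / % |
|---|---|---|---|---|---|
| zeta | 2.50 | 0 | 0.5 | 2.8 | 98.5 |
| zeta | 8.00 | 1.3 | 1.0 | 1.5 | 96.8 |
| zeta | 12.0 | 0.4 | 3.8 | 4.4 | 95.1 |
| zeta | 20.0 | 1.3 | 7.3 | 3.8 | 88.0 |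
| zeta | 30.0 | 1.3 | 11.0 | 4.0 | 83.6 |
| alpha | 2.50 | 0 | 1.6 | 4.5 | 95.4 |
| alpha | 4.00 | 0 | 2.0 | 5.6 | 93.3 |
| alpha | 8.00 | 0.1 | 6.5 | 10.2 | 84.4 |
| alpha | 15.0 | 2.0 | 15.0 | 11.8 | 73.0 |
| alpha | 30.0 | 5.0 | 28.1 | 11.9 | 51.1 |

(each reading ± 1 percentage point)

- percent here means substrate units held: one side product counts as two

* which of these there is most of at the end, counted by the substrate in it, midnight (substrate / target / intermediate / side product)
* which of these there is most of at the end, counted by the substrate in it, autumn (substrate / target / intermediate / side product)
* final amount of the leader among these, as a percentage of the substrate charged, in midnight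
* final amount of the leader among these, as a percentage of the substrate charged, in autumn

Work in logarithms. Call D the common logarithm of charged over remaining substrate, and treat the loss as pseudo-first-order with [reagent] taken at its charge. Then D is a decade constant, the decades of substrate lost per molar of reagent per hour, times [reagent] times time. [reagent] and time are yours to set, and the intermediate and target readings don't enter D, so for D the constant is what has to be good. Its error depends on where you read it. Zeta's 98.5 % at 2.50 h gives the constant a relative error of 67.2 %, zeta's last substrate reading one of 6.68 %, and alpha's last one of 2.91 %. So read it late in alpha: 0.0423 M⁻¹ h⁻¹. Zeta's last reading, at another charge, gives 0.0425 M⁻¹ h⁻¹.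

My reckoning for midnight is D = 0.203, so 62.7 % substrate, more than everything else together. For autumn, D = 0.507, so 31.2 % substrate. Alpha's last readings put 57.5 % of the lost substrate in side product, which gives autumn 39.6 % side product, more than substrate. Swapping that lead in autumn, with that share held, takes an error of 13.7 % in the constant, larger than 2.91 %.

The forecast says substrate at 65 % in midnight and side product at 44 % in autumn: “so side product leads, with a fair margin over substrate”. It names my leaders, with both figures above mine.

Midnight ends with substrate at 63.1 %, autumn with side product at 42.9 % and substrate at 34.0 %.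

    substrate + reagent ⇌ intermediate (K = 4.40 M⁻¹, k = 2.30 × 10⁻⁵ M⁻¹ s⁻¹)
    intermediate ⇌ target + by-product (K = 0.0440 M, k = 4.00 × 10⁻⁶ s⁻¹)
    substrate + intermediate → side product (k = 1.90 × 10⁻⁴ M⁻¹ s⁻¹)

In a neighbour of midnight with 0.20 M of reagent, the constant gives 45.9 % substrate at the end, and that neighbour flask holds 47 %. In midnight the constant's substrate half-life is 59.4 h, longer than the 40 h run. At 40.0 h in midnight, the forward step of substrate with reagent uses substrate 1.6 times as fast as the passing of substrate and intermediate into side product.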